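Numbering (daucane): ring A = C1–C5 (C1 quaternary with the C15 methyl, C4 carbinol with the isopropyl group, C5 ring-fusion CH). Ring B = C1, C5–C10 (C14 methyl on C8). β is the face of C15.
Cuts, last-formed first: the C8/C9 epoxide oxygen, C7–O, aroyl–O6, then C4–C5, then C8–C14, C1–C2 and C1–C15.
Enabling feature: the tertiary C4–OH of ring A lies β to the C6 oxygen of ring B (O–C4–C5–C6–O). At the C6 ketone level, C4–C5 is therefore an aldol bond between a ring B enolate at C5 and an isopropyl ketone hanging from C1.
Forward: ring B is bought as cycloheptane-1,3-dione and the C2–C4 chain is joined at C1 by conjugate addition. Ring B is then raised to the 8-methyl-7-en-6-one, the aldol addition closes ring A, and O6 is esterified before C7–C9 are oxidised.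
Stereochemistry: C1 comes from a chiral copper catalyst, C4 and C5 from equilibration against C1, and C6 from hydride delivery by C4–OH. C7 comes from an ene reaction anti to the C6 ester, and C8/C9 from epoxidation anti to the C7 silyl ether.

Key step: step 8

Assumption: the ligand enantiomer named in step 4 is taken, by analogy with related β-methyl cycloalkenones, to give the S adduct. If the sense proves opposite, its mirror image is used.

Step 1
Reactants: 1 cycloheptane-1,3-dione
Product: 2 3-isobutoxycyclohept-2-en-1-one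
Conditions: i-BuOH, PPTS (cat.), toluene, reflux, Dean–Stark trap
Reagents that add atoms: isobutanol CC(C)CO
Why: Acid-catalysed condensation of a cyclic 1,3-diketone with an alcohol under water removal gives the vinylogous ester, the usual entry to a Stork–Danheiser sequence.

Step 2
Reactants: 2 3-isobutoxycyclohept-2-en-1-one
Product: 4 3-methylcyclohept-2-en-1-one, via lithium alkoxide 3 (not isolated)
Conditions: MeLi, Et2O, −78 to 0 °C; then 1 M HCl, rt
Reagents that add atoms: methyllithium [Li]C; water O
Why: Stork–Danheiser transposition, in which 1,2-addition of MeLi to the vinylogous ester and acid-induced loss of isobutanol move the carbonyl group and leave the future C15 methyl on the enone β-carbon, the future C1.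

Step 3
Reactants: 5 4-methylpent-1-en-3-one
Product: 7 2-(2-bromoethyl)-2-isopropyl-1,3-dioxolane, via bromo ketone 6 (not isolated)
Conditions: HBr (g), CH2Cl2, 0 °C; then HOCH2CH2OH, HC(OEt)3, TsOH (cat.), rt
Reagents that add atoms: hydrogen bromide Br; ethylene glycol OCCO
Why: Conjugate hydrobromination of a vinyl ketone followed by orthoformate-driven ketalisation in the same flask is the established route to β-bromo ketals, and the mask is needed because a free ketone would not survive Grignard formation.

Step 4
Reactants: 7 2-(2-bromoethyl)-2-isopropyl-1,3-dioxolane; 4 3-methylcyclohept-2-en-1-one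
Product: 10 (S)-3-methyl-3-[2-(2-isopropyl-1,3-dioxolan-2-yl)ethyl]cycloheptan-1-one, via Grignard reagent 8 (not isolated), via magnesium enolate 9 (not isolated)
Conditions: Mg, Et2O, rt; added to 4, Cu(OTf)2 (cat.), (S)-tert-leucinol-derived N-mesityl-N′-(1-hydroxy-3,3-dimethylbutan-2-yl)imidazolinium hexafluorophosphate (cat.), Et2O, −30 °C; aq NH4Cl
Reagents that add atoms: none
Why: Copper-catalysed asymmetric conjugate addition of a Grignard reagent to a β-methyl cyclic enone under a chiral N-heterocyclic carbene ligand is an established way to all-carbon quaternary centres in six- and seven-membered rings, and the ligand decides which enone face the chain enters and so sets C1.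

Step 5
Reactants: 10 (S)-3-methyl-3-[2-(2-isopropyl-1,3-dioxolan-2-yl)ethyl]cycloheptan-1-one
Product: 12 (S)-6-methyl-6-[2-(2-isopropyl-1,3-dioxolan-2-yl)ethyl]cyclohept-2-en-1-one, via enol silane 11 (not isolated)
Conditions: LiN(iPr)2, TMSCl, THF, −78 °C; crude 11, Pd(OAc)2, MeCN, rt
Reagents that add atoms: none
Why: Saegusa–Ito oxidation, in which the amide base takes the open C7 proton rather than the neopentyl C5 proton and, because C1 carries no hydrogen, β-hydride elimination from the palladium enolate can give only the C7=C8 enone.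

Step 6
Reactants: 12 (S)-6-methyl-6-[2-(2-isopropyl-1,3-dioxolan-2-yl)ethyl]cyclohept-2-en-1-one
Product: 14 (S)-3,6-dimethyl-6-[2-(2-isopropyl-1,3-dioxolan-2-yl)ethyl]cyclohept-2-en-1-one, via enol silane 13 (not isolated)
Conditions: Me2CuLi (from CuI, MeLi), TMSCl, Et2O–THF, −78 °C; crude 13, Pd(OAc)2, MeCN, rt
Reagents that add atoms: lithium dimethylcuprate [Li+].C[Cu-]C
Why: Chlorosilane-assisted cuprate 1,4-addition brings the C14 methyl to C8 and fixes the enol silane at C6=C7, so a second Saegusa–Ito oxidation restores C7=C8 and erases the transient C8 stereocentre.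

Step 7
Reactants: 14 (S)-3,6-dimethyl-6-[2-(2-isopropyl-1,3-dioxolan-2-yl)ethyl]cyclohept-2-en-1-one
Product: 15 (S)-3,6-dimethyl-6-(4-methyl-3-oxopentyl)cyclohept-2-en-1-one
Conditions: 1 M HCl, THF, rt
Reagents that add atoms: water O
Why: Mild acid-catalysed ketal hydrolysis frees the isopropyl ketone without touching the enone or the quaternary centre.

Step 8
Reactants: 15 (S)-3,6-dimethyl-6-(4-methyl-3-oxopentyl)cyclohept-2-en-1-one
Product: 16 4β-hydroxydauc-7-en-6-one (trans-fused; 1β-CH3; 5α-H; 4α-isopropyl)
Conditions: KOH (0.2 equiv), MeOH, 0 °C, held until the composition no longer changes; AcOH quench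
Reagents that add atoms: none
Why: The base reversibly removes a C5 proton (the α′ position of the cross-conjugated enone) and the enolate adds to the side-chain C4 carbonyl, a base-mediated intramolecular ketone–ketone aldol addition of the kind long used for fused cyclopentanol ketols. Ring A closes in the 5-(enolexo)-exo-trig mode, the only closure that gives a fused five-membered ring. Site selectivity is built into 15: C7 is vinylic and cannot enolise, the C9/C14 dienolate could reach C4 only through a bridged seven-membered ring, and attack of the C3 enolate on C6 (bridged bicyclo[4.2.1] ketol, the serious competitor for a saturated cycloheptanone) or on C8 (bridged bicyclo[3.2.2] Michael adduct) would sacrifice the enone conjugation and stays reversible. C4 and C5 are set against the fixed C1 by equilibration through retro-aldol and C5 epimerisation: at C4 the isopropyl group should take the face of H5 and the hydroxyl the side of C6, where it hydrogen-bonds to the C6 carbonyl, while at C5 the trans fusion is expected to win because both ring A bonds are then equatorial on ring B, as is usual for perhydroazulen-4-ones, and the sp2 atoms C6–C8 remove the syn-axial hydrogens that the axial C15 methyl would otherwise meet. Kinetic closure probably favours a cis-fused ketol, so the mixture is left to equilibrate, and recovered 15 and minor ketols are resubmitted. Low temperature and substoichiometric base hold back E1cB loss of water to the C4=C5 dienone.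

Step 9
Reactants: 16 4β-hydroxydauc-7-en-6-one
Product: 17 dauc-7-ene-4β,6α-diol
Conditions: Me4NBH(OAc)3, MeCN–AcOH, −30 °C
Reagents that add atoms: none
Why: Evans–Saksena reduction, in which exchange of an acetate on boron for C4–OH ties the hydride to the β face and passes it to C6 through a six-membered transition state to give the 1,3-anti diol (6α-OH) in 1,2-fashion, whereas a free hydride would be expected to enter from the α face, away from C15.

Step 10
Reactants: 18 4-hydroxybenzoic acid
Product: 20 4-(tert-butyldimethylsilyloxy)benzoic acid, via bis-silyl compound 19 (not isolated)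
Conditions: TBSCl (2.2 equiv), imidazole, DMF, rt; then AcOH–THF–H2O, rt
Reagents that add atoms: tert-butyldimethylsilyl chloride CC(C)(C)[Si](C)(C)Cl
Why: Exhaustive silylation followed by selective hydrolysis of the far more labile silyl ester is the routine way to an O-silylated hydroxybenzoic acid.

Step 11
Reactants: 17 dauc-7-ene-4β,6α-diol; 20 4-(tert-butyldimethylsilyloxy)benzoic acid
Product: 21 6α-[4-(tert-butyldimethylsilyloxy)benzoyloxy]dauc-7-en-4β-ol
Conditions: DCC, DMAP, CH2Cl2, rt
Reagents that add atoms: none
Why: Steglich esterification acylates only the secondary allylic C6–OH, because the tertiary C4–OH next to the isopropyl group is inert to the acylpyridinium species.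

Step 12
Reactants: 21 6α-[4-(tert-butyldimethylsilyloxy)benzoyloxy]dauc-7-en-4β-ol
Product: 23 6α-[4-(tert-butyldimethylsilyloxy)benzoyloxy]dauc-8-ene-4β,7β-diol, via allylic hydroperoxide 22 (not isolated)
Conditions: O2, tetraphenylporphyrin (cat.), visible light, CH2Cl2, 0 °C; then PPh3
Reagents that add atoms: dioxygen O=O
Why: Schenck ene reaction, in which singlet oxygen should approach C7=C8 from the β face, away from the 6α-aroyloxy group whose oxygen atoms repel the developing perepoxide, bond to C7 and take the pseudo-axial 9β-hydrogen on the more substituted (ring) side of the alkene rather than a C14 hydrogen or the acyloxy-deactivated H6, so the double bond moves to C8=C9 and PPh3 reduction leaves the 7β-alcohol.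

Step 13
Reactants: 23 6α-[4-(tert-butyldimethylsilyloxy)benzoyloxy]dauc-8-ene-4β,7β-diol
Product: 24 6α-[4-(tert-butyldimethylsilyloxy)benzoyloxy]-7β-(triethylsilyloxy)dauc-8-en-4β-ol
Conditions: TESCl, imidazole, CH2Cl2, 0 °C
Reagents that add atoms: triethylsilyl chloride CC[Si](Cl)(CC)CC
Why: Chlorosilane/imidazole silylation picks the secondary alcohol over the tertiary one, removes a hydroxyl that would direct an oxidant to the wrong (β) face, and adds bulk on that face.

Step 14
Reactants: 24 6α-[4-(tert-butyldimethylsilyloxy)benzoyloxy]-7β-(triethylsilyloxy)dauc-8-en-4β-ol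
Product: 25 8α,9α-epoxy-6α-[4-(tert-butyldimethylsilyloxy)benzoyloxy]-7β-(triethylsilyloxy)daucan-4β-ol
Conditions: dimethyldioxirane, acetone–CH2Cl2, −20 to 0 °C
Reagents that add atoms: dimethyldioxirane CC1(C)OO1
Why: Concerted oxygen transfer from a dioxirane to the trisubstituted alkene of an allylic silyl ether should take place anti to the silyl ether, here the α face, because the β face is covered by the 7β-OTES group next to C8 and by the axial C15 methyl 1,3 to C9, and the neutral medium spares the epoxide.

Step 15
Reactants: 25 8α,9α-epoxy-6α-[4-(tert-butyldimethylsilyloxy)benzoyloxy]-7β-(triethylsilyloxy)daucan-4β-ol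
Product: 26 8α,9α-epoxy-6α-(4-hydroxybenzoyloxy)daucane-4β,7β-diol (CNP0290052.1)
Conditions: Bu4NF, AcOH (1:1), THF, 0 °C
Reagents that add atoms: none
Why: Fluoride-mediated desilylation removes the aryl and the secondary silyl ether together, and the acetic acid buffer keeps alkoxide-driven acyl migration from O6 to O7 and Payne rearrangement from starting.

Compound list
1 | cycloheptane-1,3-dione | O=C1CCCCC(=O)C1 | starting material
2 | 3-isobutoxycyclohept-2-en-1-one | CC(C)COC1=CC(=O)CCCC1 | intermediate
3 | lithium 3-isobutoxy-1-methylcyclohept-2-en-1-olate (racemic) | [Li+].[O-]C1(C)C=C(OCC(C)C)CCCC1 | intermediate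
4 | 3-methylcyclohept-2-en-1-one | CC1=CC(=O)CCCC1 | intermediate
5 | 4-methylpent-1-en-3-one | CC(C)C(=O)C=C | starting material
6 | 1-bromo-4-methylpentan-3-one | CC(C)C(=O)CCBr | intermediate
7 | 2-(2-bromoethyl)-2-isopropyl-1,3-dioxolane | CC(C)C1(CCBr)OCCO1 | intermediate
8 | [2-(2-isopropyl-1,3-dioxolan-2-yl)ethyl]magnesium bromide | CC(C)C1(CC[Mg]Br)OCCO1 | intermediate
9 | bromomagnesium C5=C6 enolate of 10 | CC(C)C1(OCCO1)CC[C@]2(C)CCCCC(O[Mg]Br)=C2 | intermediate
10 | (S)-3-methyl-3-[2-(2-isopropyl-1,3-dioxolan-2-yl)ethyl]cycloheptan-1-one | CC(C)C1(OCCO1)CC[C@]2(C)CCCCC(=O)C2 | intermediate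
11 | C6=C7 trimethylsilyl enol ether of 10 | CC(C)C1(OCCO1)CC[C@]2(C)CCCC=C(O[Si](C)(C)C)C2 | intermediate
12 | (S)-6-methyl-6-[2-(2-isopropyl-1,3-dioxolan-2-yl)ethyl]cyclohept-2-en-1-one | CC(C)C1(OCCO1)CC[C@]2(C)CCC=CC(=O)C2 | intermediate
13 | C6=C7 trimethylsilyl enol ether of the 8-methyl ketone (C8 epimers, erased in the same step) | CC(C)C1(OCCO1)CC[C@]2(C)CCC(C)C=C(O[Si](C)(C)C)C2 | intermediate
14 | (S)-3,6-dimethyl-6-[2-(2-isopropyl-1,3-dioxolan-2-yl)ethyl]cyclohept-2-en-1-one | CC(C)C1(OCCO1)CC[C@]2(C)CCC(C)=CC(=O)C2 | intermediate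
15 | (S)-3,6-dimethyl-6-(4-methyl-3-oxopentyl)cyclohept-2-en-1-one | CC(C)C(=O)CC[C@]1(C)CCC(C)=CC(=O)C1 | intermediate
16 | 4β-hydroxydauc-7-en-6-one (trans-fused, 1β-CH3, 5α-H, 4α-isopropyl) | CC(C)[C@]1(O)CC[C@]2(C)CCC(C)=CC(=O)[C@H]21 | intermediate
17 | dauc-7-ene-4β,6α-diol | CC(C)[C@]1(O)CC[C@]2(C)CCC(C)=C[C@H](O)[C@H]21 | intermediate
18 | 4-hydroxybenzoic acid | O=C(O)c1ccc(O)cc1 | starting material
19 | tert-butyldimethylsilyl 4-(tert-butyldimethylsilyloxy)benzoate | CC(C)(C)[Si](C)(C)Oc1ccc(cc1)C(=O)O[Si](C)(C)C(C)(C)C | intermediate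
20 | 4-(tert-butyldimethylsilyloxy)benzoic acid | CC(C)(C)[Si](C)(C)Oc1ccc(cc1)C(=O)O | intermediate
21 | 6α-[4-(tert-butyldimethylsilyloxy)benzoyloxy]dauc-7-en-4β-ol | CC(C)[C@]1(O)CC[C@]2(C)CCC(C)=C[C@H](OC(=O)c3ccc(O[Si](C)(C)C(C)(C)C)cc3)[C@H]21 | intermediate
22 | 7β-hydroperoxy-6α-[4-(tert-butyldimethylsilyloxy)benzoyloxy]dauc-8-en-4β-ol | CC(C)[C@]1(O)CC[C@]2(C)CC=C(C)[C@@H](OO)[C@H](OC(=O)c3ccc(O[Si](C)(C)C(C)(C)C)cc3)[C@H]21 | intermediate
23 | 6α-[4-(tert-butyldimethylsilyloxy)benzoyloxy]dauc-8-ene-4β,7β-diol | CC(C)[C@]1(O)CC[C@]2(C)CC=C(C)[C@@H](O)[C@H](OC(=O)c3ccc(O[Si](C)(C)C(C)(C)C)cc3)[C@H]21 | intermediate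
24 | 6α-[4-(tert-butyldimethylsilyloxy)benzoyloxy]-7β-(triethylsilyloxy)dauc-8-en-4β-ol | CC(C)[C@]1(O)CC[C@]2(C)CC=C(C)[C@@H](O[Si](CC)(CC)CC)[C@H](OC(=O)c3ccc(O[Si](C)(C)C(C)(C)C)cc3)[C@H]21 | intermediate
25 | 8α,9α-epoxy-6α-[4-(tert-butyldimethylsilyloxy)benzoyloxy]-7β-(triethylsilyloxy)daucan-4β-ol | CC(C)[C@]1(O)CC[C@]2(C)C[C@@H]3O[C@]3(C)[C@@H](O[Si](CC)(CC)CC)[C@H](OC(=O)c3ccc(O[Si](C)(C)C(C)(C)C)cc3)[C@H]21 | intermediate
26 | 8α,9α-epoxy-6α-(4-hydroxybenzoyloxy)daucane-4β,7β-diol (CNP0290052.1) | CC(C)[C@]1(O)CC[C@]2(C)C[C@@H]3O[C@]3(C)[C@@H](O)[C@H](OC(=O)c3ccc(O)cc3)[C@H]21 | target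

Total step count: 15. Longest linear sequence: 13 (steps 1, 2, 4–9, 11–15).

Steps most likely to fail

Step 8. The equilibrium may stay with the open diketone, settle on a cis-fused ketol, or drain away through loss of water. The fallback makes the C4–C5 bond irreversibly from a preformed, regiodefined enolate, as an intramolecular Reformatsky reaction.
- It sets out from 14. Kinetic α′-deprotonation with LiN(iPr)2 in the presence of TMSCl gives the cross-conjugated trimethylsilyl dienol ether F1.
- NBS in THF at −78 °C turns this into the 5-bromo enone F2.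
- 1 M HCl in THF frees the side-chain ketone to give the bromo diketone F3.
- SmI2 in THF at −78 °C reduces the C5–Br bond to a trivalent samarium enolate. This adds to C4 within a chelate that holds O4 on the side of C6, and it is protonated cold before retro-aldol or dehydration can begin.
- The route is rejoined at 16. If the ring fusion comes out cis, a short exposure to the base of step 8 remains open.

Step 12. The ene reaction may lose regiochemical control, by abstraction of a C14 hydrogen or of the well-aligned H6, or it may lose facial control. The fallback fixes both through a carbonyl transposition.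
- It sets out from 21. Allylic oxidation of the ring methylene C9 with CrO3 and 3,5-dimethylpyrazole in CH2Cl2 gives the 7-en-9-one F4.
- Nucleophilic epoxidation with t-BuOOH and DBU, anti to the 6α-ester, gives the 7β,8β-epoxy-9-ketone F5.
- Wharton transposition with N2H4·H2O and AcOH in MeOH places the alkene unambiguously at C8=C9, while C7–O keeps the configuration of the epoxide.
- The route is rejoined at 23.

Step 14. Facial selectivity of oxygen transfer may be poor, because ring B is flexible and the 6α-ester also screens part of the α face.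

Further compounds
F1 | step 8 | C5=C6 trimethylsilyl dienol ether of 14 | CC(C)C1(OCCO1)CC[C@]2(C)CCC(C)=CC(O[Si](C)(C)C)=C2
F2 | step 8 | 7-bromo-3,6-dimethyl-6-[2-(2-isopropyl-1,3-dioxolan-2-yl)ethyl]cyclohept-2-en-1-one (bromine on daucane C5, epimers; C1 as in 14) | CC(C)C1(OCCO1)CC[C@]2(C)CCC(C)=CC(=O)C2Br
F3 | step 8 | 7-bromo-3,6-dimethyl-6-(4-methyl-3-oxopentyl)cyclohept-2-en-1-one (bromine on daucane C5, epimers; C1 as in 15) | CC(C)C(=O)CC[C@]1(C)CCC(C)=CC(=O)C1Br
F4 | step 12 | 6α-[4-(tert-butyldimethylsilyloxy)benzoyloxy]-4β-hydroxydauc-7-en-9-one | CC(C)[C@]1(O)CC[C@]2(C)CC(=O)C(C)=C[C@H](OC(=O)c3ccc(O[Si](C)(C)C(C)(C)C)cc3)[C@H]21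
F5 | step 12 | 7β,8β-epoxy-6α-[4-(tert-butyldimethylsilyloxy)benzoyloxy]-4β-hydroxydaucan-9-one | CC(C)[C@]1(O)CC[C@]2(C)CC(=O)[C@@]3(C)O[C@H]3[C@H](OC(=O)c4ccc(O[Si](C)(C)C(C)(C)C)cc4)[C@H]21
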